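Ring C of the upper flavan is cut at O1–C2 and C4–C4a: its ring A becomes 3-(benzyloxy)phenol and C2–C3–C4 becomes a cis-aryloxirane whose neighbouring carbinol carbon (C4) sits on C8 of a benzylated (−)-fisetinidol, made from (+)-taxifolin by 5-deoxygenation and C4 reduction. The key step exploits that C2 and C4 are both benzylic: the phenoxide opens the oxirane at C2 with inversion (O1–C2), then acid ionises C4, which sits on the lower C8 between O1 and O7, and the tethered arene closes ring C (C4–C4a) anti to the C3 hydroxyl. A catalyst-set carbinol centre relays to the oxirane and is then erased.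

Key step: step 12

Remark: flavan numbering is used throughout; "upper" is the unit that carries the C4–aryl bond, "lower" is the C8-linked unit, and (+)-taxifolin is the (2R,3R) compound sold as dihydroquercetin.

Step 1
Reactants: 1 (+)-taxifolin
Product: 2 7,3',4'-tri-O-benzyltaxifolin
Conditions: BnBr (3.2 equiv), K2CO3, DMF, 0 °C → rt
Reagents that add atoms: benzyl bromide BrCc1ccccc1
Why: Williamson etherification of the three most acidic phenols (7, 3', 4') with mild carbonate leaves the 5-OH (hydrogen-bonded to the C4 carbonyl) and the secondary 3-OH free, and the two stereocentres bought with taxifolin are not touched.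

Step 2
Reactants: 2 7,3',4'-tri-O-benzyltaxifolin
Product: 3 7,3',4'-tri-O-benzyltaxifolin 5-O-triflate
Conditions: PhNTf2, Et3N, DMAP (cat.), CH2Cl2, rt
Reagents that add atoms: N-phenylbis(trifluoromethanesulfonimide) O=S(=O)(N(c1ccccc1)S(=O)(=O)C(F)(F)F)C(F)(F)F
Why: Phenol triflation with N-phenyltriflimide is chemoselective for the remaining 5-phenol over the secondary alcohol and needs only an amine base.

Step 3
Reactants: 3 7,3',4'-tri-O-benzyltaxifolin 5-O-triflate
Product: 4 7,3',4'-tri-O-benzylfustin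
Conditions: Pd(OAc)2 (5 mol%), 1,3-bis(diphenylphosphino)propane, HCO2H, Et3N, DMF, 70 °C
Reagents that add atoms: none
Why: Pd-catalysed formate reduction of the aryl triflate (oxidative addition is accelerated by the ortho carbonyl) removes the 5-oxygen, while the homogeneous Pd–phosphine system should leave benzyl ethers and both stereocentres intact.

Step 4
Reactants: 4 7,3',4'-tri-O-benzylfustin
Product: 6 7,3',4'-tri-O-benzyl-(−)-fisetinidol, via flavan-3,4-diol 5 (not isolated)
Conditions: NaBH4, THF/MeOH, 0 °C; then CH2Cl2, Et3SiH, TFA, −20 → 0 °C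
Reagents that add atoms: none
Why: Hydride reduction of the ketone followed by ionic hydrogenation: the benzylic C4 alcohol ionises to a cation stabilised by O1 and the para 7-benzyloxy group and is reduced by Et3SiH, so C2 and C3 keep their configuration.

Step 5
Reactants: 6 7,3',4'-tri-O-benzyl-(−)-fisetinidol
Product: 7 3,7,3',4'-tetra-O-benzyl-(−)-fisetinidol
Conditions: NaH, BnBr, Bu4NI (cat.), DMF, 0 °C → rt
Reagents that add atoms: benzyl bromide BrCc1ccccc1
Why: Williamson etherification caps the secondary alcohol so that it neither quenches the aryllithium of step 8 nor traps the C4 cation of step 12.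

Step 6
Reactants: 8 3,4-bis(benzyloxy)benzaldehyde
Product: 9 1,2-bis(benzyloxy)-4-ethynylbenzene
Conditions: dimethyl (1-diazo-2-oxopropyl)phosphonate, K2CO3, MeOH, rt
Reagents that add atoms: dimethyl (1-diazo-2-oxopropyl)phosphonate COP(=O)(OC)C(=[N+]=[N-])C(C)=O
Why: Ohira–Bestmann (Seyferth–Gilbert) homologation converts the aldehyde into the terminal alkyne under mild carbonate conditions.

Step 7
Reactants: 9 1,2-bis(benzyloxy)-4-ethynylbenzene
Product: 11 3-[3,4-bis(benzyloxy)phenyl]-N-methoxy-N-methylprop-2-ynamide, via lithium acetylide 10 (not isolated)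
Conditions: n-BuLi, THF, −78 °C; then N-methoxy-N-methylcarbamoyl chloride, −78 °C → rt
Reagents that add atoms: N-methoxy-N-methylcarbamoyl chloride CON(C)C(Cl)=O
Why: Acylation of the lithium acetylide by the carbamoyl chloride gives the alkynyl Weinreb amide directly.

Step 8
Reactants: 7 3,7,3',4'-tetra-O-benzyl-(−)-fisetinidol; 11 3-[3,4-bis(benzyloxy)phenyl]-N-methoxy-N-methylprop-2-ynamide
Product: 13 8-aroyl ynone 1-[(2R,3S)-3,7-bis(benzyloxy)-2-[3,4-bis(benzyloxy)phenyl]chroman-8-yl]-3-[3,4-bis(benzyloxy)phenyl]prop-2-yn-1-one, via 8-lithioflavan 12 (not isolated)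
Conditions: n-BuLi (1.2 equiv), THF, −20 → 0 °C; then 11, −78 → −30 °C; cold 1 M HCl quench
Reagents that add atoms: none
Why: Directed ortho-metalation occurs at C8, the only aryl C–H flanked by two ether oxygens (O1 and 7-OBn), and acyl substitution on the Weinreb amide stops at the ketone because the chelated tetrahedral adduct survives until the quench.

Step 9
Reactants: 13 8-aroyl ynone
Product: 14 (1S)-1-[(2R,3S)-3,7-bis(benzyloxy)-2-[3,4-bis(benzyloxy)phenyl]chroman-8-yl]-3-[3,4-bis(benzyloxy)phenyl]prop-2-yn-1-ol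
Conditions: (R)-2-methyl-CBS-oxazaborolidine (0.5 equiv), BH3·SMe2, THF, −30 °C; MeOH quench
Reagents that add atoms: none
Why: Corey–Bakshi–Shibata reduction with the di-ortho-oxygenated aryl group as the large and the alkynyl group as the small substituent should deliver hydride to the face that gives the (S)-carbinol, and any minor epimer is a separable diastereomer because of the lower-unit stereocentres.

Step 10
Reactants: 14 (1S)-propargylic alcohol
Product: 15 (1S,2Z)-1-[(2R,3S)-3,7-bis(benzyloxy)-2-[3,4-bis(benzyloxy)phenyl]chroman-8-yl]-3-[3,4-bis(benzyloxy)phenyl]prop-2-en-1-ol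
Conditions: H2 (1 atm), Pd/CaCO3 poisoned with Pb(OAc)2 (Lindlar catalyst), quinoline, EtOAc, rt
Reagents that add atoms: none
Why: Lindlar semihydrogenation adds H2 syn to the alkyne on the poisoned Pd surface, giving the Z-alkene without hydrogenolysis of benzyl ethers.

Step 11
Reactants: 15 (1S,2Z)-allylic alcohol
Product: 16 (R)-[(2R,3S)-3,7-bis(benzyloxy)-2-[3,4-bis(benzyloxy)phenyl]chroman-8-yl][(2S,3R)-3-[3,4-bis(benzyloxy)phenyl]oxiran-2-yl]methanol
Conditions: dimethyldioxirane (1.2 equiv, acetone solution), CH2Cl2, −20 °C; concentrated cold and used crude at once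
Reagents that add atoms: dimethyldioxirane CC1(C)OO1
Why: Hydroxyl-directed epoxidation under 1,3-allylic strain control: the carbinol C–H eclipses the Z-alkene and the hydrogen-bonded dioxirane adds to the face syn to OH and anti to the bulky aryl group, so the (S)-carbinol relays its configuration to the threo (2S,3R)-cis-oxirane, and neutral volatile dimethyldioxirane avoids acid that would open the electron-rich aryl oxirane.

Step 12
Reactants: 16 threo cis-epoxy alcohol; 17 3-(benzyloxy)phenol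
Product: 19 hepta-O-benzyl dimer (2S,3S,4S)-7-(benzyloxy)-2-[3,4-bis(benzyloxy)phenyl]-4-[(2R,3S)-3,7-bis(benzyloxy)-2-[3,4-bis(benzyloxy)phenyl]chroman-8-yl]chroman-3-ol, via aryl ether diol 18 (not isolated)
Conditions: 17 (1.5 equiv), KOt-Bu (1.2 equiv), 18-crown-6, THF, 55 °C; then CH2Cl2 (dilution), TFA, −40 → 0 °C
Reagents that add atoms: none
Why: Stage one is an SN2 (Williamson-type) opening of the oxirane by the potassium phenoxide at the benzylic carbon C2, so O1–C2 forms with inversion (the 3R oxirane carbon becomes 2S) while C3 keeps its oxygen and configuration, attack at C3 being disfavoured because that carbon lacks benzylic activation and is shielded by the bulky carbinol. Stage two is an intramolecular Friedel–Crafts alkylation: TFA ionises the C4 carbinol to a cation stabilised by both ortho oxygens (O1 and O7) of the lower ring A, and the tethered resorcinol ring attacks through its carbon para to the benzyloxy group, forming C4–C4a. Only ring C closes, as a six-membered ring with the arene C8a=C4a bond inside it (6-endo with respect to the arene π bond); the closest known reaction types are the phenoxide opening of aryl glycidols and the acid-mediated cyclisation of 3-aryloxy-1-arylpropanols to 4-arylchromans. C2 is controlled by the oxirane (stereospecific inversion), C3 is carried over, and C4 is set by 1,3-allylic strain: the C3–H bond eclipses the plane of the 2,6-dioxygenated benzylic cation, which puts the C3 hydroxyl on one face and C2 with its tethered arene on the other, so the new aryl–C4 bond should form anti to O3 and leave the lower unit 3,4-trans to the hydroxyl and 2,4-trans to ring B. The step needs O- rather than C-alkylation in stage one (crown-complexed potassium phenoxide in THF), C2 over C3 regioselectivity, and cyclisation para rather than ortho to the benzyloxy group (the ortho site lies between two oxygens and is hindered). The configuration of the carbinol in 16 is irrelevant at this point because it is erased on ionisation.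

Step 13
Reactants: 19 hepta-O-benzyl dimer
Product: 20 target (2S,3S,4S)-2-(3,4-dihydroxyphenyl)-4-[(2R,3S)-2-(3,4-dihydroxyphenyl)-3,7-dihydroxychroman-8-yl]chromane-3,7-diol
Conditions: H2 (1 atm), Pd(OH)2/C, THF/MeOH, rt
Reagents that add atoms: none
Why: Hydrogenolysis of the seven benzyl ethers over Pd(OH)2/C under mild conditions should not cleave the cyclic benzylic C2–O1 ether or the C4–aryl bond and touches no stereocentre.

Compound list
1 | (+)-taxifolin, (2R,3R)-2-(3,4-dihydroxyphenyl)-3,5,7-trihydroxychroman-4-one | Oc1cc(O)c2c(c1)O[C@H](c1ccc(O)c(O)c1)[C@@H](O)C2=O | starting material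
2 | 7,3',4'-tri-O-benzyltaxifolin, (2R,3R)-7-(benzyloxy)-2-[3,4-bis(benzyloxy)phenyl]-3,5-dihydroxychroman-4-one | c1ccccc1COc1cc(O)c2c(c1)O[C@H](c1ccc(OCc3ccccc3)c(OCc3ccccc3)c1)[C@@H](O)C2=O | intermediate
3 | 5-O-triflate of 2, (2R,3R)-7-(benzyloxy)-2-[3,4-bis(benzyloxy)phenyl]-3-hydroxy-4-oxochroman-5-yl trifluoromethanesulfonate | c1ccccc1COc1cc(OS(=O)(=O)C(F)(F)F)c2c(c1)O[C@H](c1ccc(OCc3ccccc3)c(OCc3ccccc3)c1)[C@@H](O)C2=O | intermediate
4 | 7,3',4'-tri-O-benzylfustin, (2R,3R)-7-(benzyloxy)-2-[3,4-bis(benzyloxy)phenyl]-3-hydroxychroman-4-one | c1ccccc1COc1ccc2c(c1)O[C@H](c1ccc(OCc3ccccc3)c(OCc3ccccc3)c1)[C@@H](O)C2=O | intermediate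
5 | (2R,3S,4R)-7-(benzyloxy)-2-[3,4-bis(benzyloxy)phenyl]chromane-3,4-diol (2,3-trans-3,4-trans) | c1ccccc1COc1ccc2c(c1)O[C@H](c1ccc(OCc3ccccc3)c(OCc3ccccc3)c1)[C@@H](O)[C@@H]2O | intermediate
6 | 7,3',4'-tri-O-benzyl-(−)-fisetinidol, (2R,3S)-7-(benzyloxy)-2-[3,4-bis(benzyloxy)phenyl]chroman-3-ol | c1ccccc1COc1ccc2c(c1)O[C@H](c1ccc(OCc3ccccc3)c(OCc3ccccc3)c1)[C@@H](O)C2 | intermediate
7 | 3,7,3',4'-tetra-O-benzyl-(−)-fisetinidol, (2R,3S)-3,7-bis(benzyloxy)-2-[3,4-bis(benzyloxy)phenyl]chromane | c1ccccc1COc1ccc2c(c1)O[C@H](c1ccc(OCc3ccccc3)c(OCc3ccccc3)c1)[C@@H](OCc1ccccc1)C2 | intermediate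
8 | 3,4-bis(benzyloxy)benzaldehyde | O=Cc1ccc(OCc2ccccc2)c(OCc2ccccc2)c1 | starting material
9 | 1,2-bis(benzyloxy)-4-ethynylbenzene | C#Cc1ccc(OCc2ccccc2)c(OCc2ccccc2)c1 | intermediate
10 | lithium [3,4-bis(benzyloxy)phenyl]acetylide | [Li]C#Cc1ccc(OCc2ccccc2)c(OCc2ccccc2)c1 | intermediate
11 | 3-[3,4-bis(benzyloxy)phenyl]-N-methoxy-N-methylprop-2-ynamide | CON(C)C(=O)C#Cc1ccc(OCc2ccccc2)c(OCc2ccccc2)c1 | intermediate
12 | 8-lithio derivative of 7 | [Li]c1c(OCc3ccccc3)ccc2c1O[C@H](c1ccc(OCc3ccccc3)c(OCc3ccccc3)c1)[C@@H](OCc1ccccc1)C2 | intermediate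
13 | 1-[(2R,3S)-3,7-bis(benzyloxy)-2-[3,4-bis(benzyloxy)phenyl]chroman-8-yl]-3-[3,4-bis(benzyloxy)phenyl]prop-2-yn-1-one | O=C(C#Cc1ccc(OCc2ccccc2)c(OCc2ccccc2)c1)c1c(OCc3ccccc3)ccc2c1O[C@H](c1ccc(OCc3ccccc3)c(OCc3ccccc3)c1)[C@@H](OCc1ccccc1)C2 | intermediate
14 | (1S)-propargylic alcohol from 13 | O[C@H](c1c(OCc3ccccc3)ccc2c1O[C@H](c1ccc(OCc3ccccc3)c(OCc3ccccc3)c1)[C@@H](OCc1ccccc1)C2)C#Cc1ccc(OCc2ccccc2)c(OCc2ccccc2)c1 | intermediate
15 | (1S,2Z)-allylic alcohol from 14 | O[C@H](c1c(OCc3ccccc3)ccc2c1O[C@H](c1ccc(OCc3ccccc3)c(OCc3ccccc3)c1)[C@@H](OCc1ccccc1)C2)/C=C\c1ccc(OCc2ccccc2)c(OCc2ccccc2)c1 | intermediate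
16 | threo cis-epoxy alcohol, (R)-carbinol on C8 of the lower unit with a (2S,3R)-3-[3,4-bis(benzyloxy)phenyl]oxiran-2-yl group | O[C@H](c1c(OCc3ccccc3)ccc2c1O[C@H](c1ccc(OCc3ccccc3)c(OCc3ccccc3)c1)[C@@H](OCc1ccccc1)C2)[C@@H]1O[C@@H]1c1ccc(OCc2ccccc2)c(OCc2ccccc2)c1 | intermediate
17 | 3-(benzyloxy)phenol | Oc1cccc(OCc2ccccc2)c1 | starting material
18 | (1R,2S,3S)-3-[3-(benzyloxy)phenoxy]-3-[3,4-bis(benzyloxy)phenyl]-1-[(2R,3S)-3,7-bis(benzyloxy)-2-[3,4-bis(benzyloxy)phenyl]chroman-8-yl]propane-1,2-diol | O[C@H](c1c(OCc3ccccc3)ccc2c1O[C@H](c1ccc(OCc3ccccc3)c(OCc3ccccc3)c1)[C@@H](OCc1ccccc1)C2)[C@H](O)[C@H](c1ccc(OCc2ccccc2)c(OCc2ccccc2)c1)Oc1cccc(OCc2ccccc2)c1 | intermediate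
19 | hepta-O-benzyl dimer, upper unit (2S,3S,4S) with free 3-OH, lower unit (2R,3S) | c3ccccc3COc1ccc2c(c1)O[C@@H](c1ccc(OCc3ccccc3)c(OCc3ccccc3)c1)[C@@H](O)[C@@H]2c1c(OCc3ccccc3)ccc2c1O[C@H](c1ccc(OCc3ccccc3)c(OCc3ccccc3)c1)[C@@H](OCc1ccccc1)C2 | intermediate
20 | CNP0189433.2, (2S,3S,4S)-2-(3,4-dihydroxyphenyl)-4-[(2R,3S)-2-(3,4-dihydroxyphenyl)-3,7-dihydroxychroman-8-yl]chromane-3,7-diol | Oc1ccc2c(c1)O[C@@H](c1ccc(O)c(O)c1)[C@@H](O)[C@@H]2c1c(O)ccc2c1O[C@H](c1ccc(O)c(O)c1)[C@@H](O)C2 | target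

Total step count: 13. Longest linear sequence: 11 steps (steps 1–5 and 8–13, from (+)-taxifolin).

Steps most likely to fail

Step 12 (key step). What may go wrong: loss of facial control when the tethered arene adds to the C4 cation (attack syn to the C3 hydroxyl), a 1,2-hydride shift of the cation next to the free C3 hydroxyl, or opening of the oxirane at C3 in stage one. Fallback: the two bond formations are separated and the C4 face is fixed by neighbouring-group participation instead of allylic strain. Setting out from 16, the phenoxide opening is run alone and 18 is isolated. Both hydroxyls are acetylated (Ac2O, pyridine, DMAP) to give the 1,2-di-O-acetate of 18 F1. TMSOTf in CH2Cl2 at −40 °C ionises the C4 acetate; the C3 acetate bridges to C4 as a trans-1,3-dioxolan-2-ylium ion and the tethered arene must enter anti to it, which should give the 3-O-acetate of 19 F2. K2CO3 in MeOH/THF removes the acetate and the route is rejoined at 19.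

Step 11. What may go wrong: acid- or silica-induced opening of the electron-rich cis-aryloxirane while it is formed and handled, over-oxidation of the electron-rich rings, or insufficient hydroxyl direction. Fallback: the oxirane stereocentres are set by catalyst control on a small fragment, and the carbinol is then made without stereocontrol, which is permitted because step 12 erases it. Setting out from 9, lithium acetylide 10 and paraformaldehyde give 3-[3,4-bis(benzyloxy)phenyl]prop-2-yn-1-ol F3. Lindlar semihydrogenation gives (Z)-3-[3,4-bis(benzyloxy)phenyl]prop-2-en-1-ol F4. Vanadium-catalysed asymmetric epoxidation (VO(Oi-Pr)3, chiral bis-hydroxamic acid ligand, t-BuOOH) gives [(2S,3R)-3-[3,4-bis(benzyloxy)phenyl]oxiran-2-yl]methanol F5. Parikh–Doering oxidation (SO3·pyridine, DMSO, i-Pr2NEt) gives (2R,3R)-3-[3,4-bis(benzyloxy)phenyl]oxirane-2-carbaldehyde F6. Addition of aryllithium 12 (made from 7 as in step 8) at −78 °C gives 16 together with the (S)-carbinol epimer of 16 F7. Both epimers are taken through the conditions of step 12 and the route is rejoined at 19.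

Step 8. What may go wrong: competing metalation of the benzylic OCH2 groups followed by Wittig rearrangement, or slow or conjugate addition of the hindered aryllithium to the ynamide. Fallback: the C8–C bond is made with a small electrophile and the ynone is reached by addition and oxidation. Setting out from 7, aryllithium 12 (or the arylmagnesium species made with TMPMgCl·LiCl) is quenched with DMF to give the 8-carbaldehyde of 7 F8. Lithium acetylide 10 adds to it to give 14 together with the (1R)-epimer of 14 F9. MnO2 in CH2Cl2 oxidises both epimers to the ynone and the route is rejoined at 13.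

Further compounds
F1 | step 12 | 1,2-di-O-acetate of 18 | CC(=O)O[C@H](c1c(OCc3ccccc3)ccc2c1O[C@H](c1ccc(OCc3ccccc3)c(OCc3ccccc3)c1)[C@@H](OCc1ccccc1)C2)[C@H](OC(C)=O)[C@H](c1ccc(OCc2ccccc2)c(OCc2ccccc2)c1)Oc1cccc(OCc2ccccc2)c1
F2 | step 12 | 3-O-acetate of 19 | c3ccccc3COc1ccc2c(c1)O[C@@H](c1ccc(OCc3ccccc3)c(OCc3ccccc3)c1)[C@@H](OC(C)=O)[C@@H]2c1c(OCc3ccccc3)ccc2c1O[C@H](c1ccc(OCc3ccccc3)c(OCc3ccccc3)c1)[C@@H](OCc1ccccc1)C2
F3 | step 11 | 3-[3,4-bis(benzyloxy)phenyl]prop-2-yn-1-ol | OCC#Cc1ccc(OCc2ccccc2)c(OCc2ccccc2)c1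
F4 | step 11 | (Z)-3-[3,4-bis(benzyloxy)phenyl]prop-2-en-1-ol | OC/C=C\c1ccc(OCc2ccccc2)c(OCc2ccccc2)c1
F5 | step 11 | [(2S,3R)-3-[3,4-bis(benzyloxy)phenyl]oxiran-2-yl]methanol | OC[C@@H]1O[C@@H]1c1ccc(OCc2ccccc2)c(OCc2ccccc2)c1
F6 | step 11 | (2R,3R)-3-[3,4-bis(benzyloxy)phenyl]oxirane-2-carbaldehyde | O=C[C@@H]1O[C@@H]1c1ccc(OCc2ccccc2)c(OCc2ccccc2)c1
F7 | step 11 | (S)-carbinol epimer of 16 | O[C@@H](c1c(OCc3ccccc3)ccc2c1O[C@H](c1ccc(OCc3ccccc3)c(OCc3ccccc3)c1)[C@@H](OCc1ccccc1)C2)[C@@H]1O[C@@H]1c1ccc(OCc2ccccc2)c(OCc2ccccc2)c1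
F8 | step 8 | 8-carbaldehyde of 7, (2R,3S)-3,7-bis(benzyloxy)-2-[3,4-bis(benzyloxy)phenyl]chromane-8-carbaldehyde | O=Cc1c(OCc3ccccc3)ccc2c1O[C@H](c1ccc(OCc3ccccc3)c(OCc3ccccc3)c1)[C@@H](OCc1ccccc1)C2
F9 | step 8 | (1R)-epimer of 14 | O[C@@H](c1c(OCc3ccccc3)ccc2c1O[C@H](c1ccc(OCc3ccccc3)c(OCc3ccccc3)c1)[C@@H](OCc1ccccc1)C2)C#Cc1ccc(OCc2ccccc2)c(OCc2ccccc2)c1
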